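**Plan**

1. Retrosynthesis: the oxirane goes back to the ring C olefin; the CH2–C bond at the ring C carbon that carries the two-carbon bridge is cut, giving ring A/B iodide 22 and ring C/D enone 36; ring A is cut at its O–C(CH3)2 bond, ring B at its CH2–C(CH3)(OH) bond, ring C at its C=C bond.
2. Enabling feature: in ring B the O-bearing ring-fusion CH and the carbinol carbon C(CH3)(OH) are 1,4 to each other, so the carbinol carbon can be stored as the carbonyl of a γ-butyrolactone whose ring oxygen is the future ring A oxygen; a two-carbon iodide arm on the O–CH carbon then closes ring B onto that carbonyl and sets the hydroxyl free as a 4-hydroxycyclohexanone.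
3. Forward, rings A/B: catalytic alkynylation (the one catalyst-made stereocentre) → butenolide → anti conjugate methylation (quaternary centre) → anti enolate alkylation → SmI2 closure of ring B → equatorial methyl addition (carbinol centre) → alkoxymercuration closes ring A.
4. Rings C/D: (R)-linalool supplies the ring D carbinol centre; directed epoxidation, anti epoxide opening and contrasteric hydroboration relay it to both ring-fusion CH centres; enone metathesis closes ring C.
5. Union and end game: 1,2-addition of the alkyllithium from 22 to 36, palladium–formate hydrogenolysis of the allylic carbonate (sets the side-chain CH centre and the trisubstituted olefin), desilylation, then bromohydrin closure places the oxirane on the face opposite to electrophile attack.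

Key step: step 7

Remark: rings are lettered A (oxepanone), B (cyclohexane), C (seven-membered carbocycle), D (cyclopentane). Alcohol 19 is formed and used as a mixture of epimers at its new ring A carbinol carbon; that centre becomes the ketone in step 10.

Step 1
Reactants: 1 3-(tert-butyldimethylsilyloxy)propanal; 2 methyl propiolate
Product: 4 methyl (R)-6-(tert-butyldimethylsilyloxy)-4-hydroxyhex-2-ynoate, via zinc acetylide 3 (not isolated)
Conditions: Me2Zn (3 equiv), ProPhenol ligand [2,6-bis{[2-(hydroxydiphenylmethyl)pyrrolidin-1-yl]methyl}-4-methylphenol, 10 mol %, the enantiomer that delivers the R alcohol], toluene, 0 °C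
Reagents that add atoms: none
Why: Catalytic enantioselective addition of a zinc acetylide to an aldehyde (dinuclear zinc–ProPhenol catalysis) should set the only catalyst-derived stereocentre, the future ring-fusion O–CH carbon, from which the other ring A/B centres are relayed.

Step 2
Reactants: 4 methyl (R)-6-(tert-butyldimethylsilyloxy)-4-hydroxyhex-2-ynoate; 5 5-bromo-2-methylpent-2-ene
Product: 8 (R)-5-[2-(tert-butyldimethylsilyloxy)ethyl]-4-(4-methylpent-3-en-1-yl)furan-2(5H)-one, via Grignard reagent 6 (not isolated), via Z-hydroxy enoate 7 (not isolated)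
Conditions: 5, Mg, THF, rt; CuBr·SMe2, −78 °C; then 4, −78 → −40 °C; aq. NH4Cl; PPTS (cat.), CH2Cl2, rt
Reagents that add atoms: none
Why: syn-Carbocupration of the ynoate (cuprate addition to a γ-hydroxy alkynoate) places the ester cis to the carbinol, so the hydroxy enoate lactonises to the β-substituted butenolide; the carbinol centre is not touched.

Step 3
Reactants: 8 (R)-5-[2-(tert-butyldimethylsilyloxy)ethyl]-4-(4-methylpent-3-en-1-yl)furan-2(5H)-one
Product: 10 (4R,5R)-5-[2-(tert-butyldimethylsilyloxy)ethyl]-4-methyl-4-(4-methylpent-3-en-1-yl)dihydrofuran-2(3H)-one, via silyl ketene acetal 9 (not isolated)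
Conditions: MeMgBr (2.5 equiv), CuBr·SMe2 (20 mol %), TMSCl (3 equiv), THF, −78 → −30 °C; then 1 M aq. HCl
Reagents that add atoms: methylmagnesium bromide C[Mg]Br
Why: Copper-catalysed, TMSCl-accelerated conjugate addition to the butenolide should deliver methyl anti to the γ-substituent, so the new quaternary centre carries its methyl trans and its methylpentenyl chain cis to the silyloxyethyl arm.

Step 4
Reactants: 10 (4R,5R)-5-[2-(tert-butyldimethylsilyloxy)ethyl]-4-methyl-4-(4-methylpent-3-en-1-yl)dihydrofuran-2(3H)-one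
Product: 12 (3R,4R,5R)-5-[2-(tert-butyldimethylsilyloxy)ethyl]-3-(2-chloroethyl)-4-methyl-4-(4-methylpent-3-en-1-yl)dihydrofuran-2(3H)-one, via lithium enolate 11 (not isolated)
Conditions: LDA, THF, −78 °C; then ClCH2CH2OTf, −78 → −40 °C
Reagents that add atoms: 2-chloroethyl trifluoromethanesulfonate ClCCOS(=O)(=O)C(F)(F)F
Why: Lactone enolate alkylation at the triflate carbon (chloride untouched) should occur on the face of the small methyl group, anti to the methylpentenyl chain on the adjacent quaternary carbon and to the γ-arm, giving the α-centre that later carries an equatorial side chain in ring B.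

Step 5
Reactants: 12 (3R,4R,5R)-5-[2-(tert-butyldimethylsilyloxy)ethyl]-3-(2-chloroethyl)-4-methyl-4-(4-methylpent-3-en-1-yl)dihydrofuran-2(3H)-one
Product: 13 (3R,4R,5R)-3-(2-chloroethyl)-5-(2-hydroxyethyl)-4-methyl-4-(4-methylpent-3-en-1-yl)dihydrofuran-2(3H)-one
Conditions: HF·pyridine, pyridine, THF, 0 °C → rt
Reagents that add atoms: none
Why: Fluoride cleavage of a primary silyl ether; lactone, alkyl chloride and alkene are inert and no stereocentre is involved.

Step 6
Reactants: 13 (3R,4R,5R)-3-(2-chloroethyl)-5-(2-hydroxyethyl)-4-methyl-4-(4-methylpent-3-en-1-yl)dihydrofuran-2(3H)-one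
Product: 14 (3R,4R,5R)-3-(2-chloroethyl)-5-(2-iodoethyl)-4-methyl-4-(4-methylpent-3-en-1-yl)dihydrofuran-2(3H)-one
Conditions: I2, PPh3, imidazole, CH2Cl2, 0 °C
Reagents that add atoms: iodine II
Why: Appel iodination of the primary alcohol (SN2 at a CH2 carbon) gives the iodide that is reduced selectively in the next step.

Step 7
Reactants: 14 (3R,4R,5R)-3-(2-chloroethyl)-5-(2-iodoethyl)-4-methyl-4-(4-methylpent-3-en-1-yl)dihydrofuran-2(3H)-one
Product: 16 (2R,3R,4R)-2-(2-chloroethyl)-4-hydroxy-3-methyl-3-(4-methylpent-3-en-1-yl)cyclohexan-1-one, via samarium hemiketal alkoxide 15 (not isolated)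
Conditions: SmI2 (2.5 equiv), Fe(dbm)3 [tris(dibenzoylmethanato)iron, 2 mol %], THF, −30 °C → rt; aq. NH4Cl
Reagents that add atoms: none
Why: Two single-electron transfers from divalent samarium turn the primary C–I bond into a primary alkylsamarium, which adds to the lactone carbonyl lying 1,3 across the ring oxygen from the carbon that carries the iodoethyl arm; the closest known reaction type is the SmI2 Barbier-type intramolecular nucleophilic acyl substitution of iodoalkyl esters and lactones. Ring B is closed in a 6-exo-trig mode (the carbonyl oxygen stays outside the new carbocycle) through the 7-oxabicyclo[2.2.1]heptan-1-olate 15, whose collapse on work-up breaks the acyl C–O bond and releases the ring-fusion hydroxyl. No stereocentre is created: the O–CH, quaternary and α-CH centres of the lactone pass into ring B unchanged because no bond to them is broken, and the old lactone carbonyl becomes the ring B ketone that is methylated in step 8. The step needs chemoselectivity for C–I over C–Cl, which the much easier reduction of a primary iodide by SmI2 in THF without HMPA should secure, and for the lactone carbonyl over the product ketone, which stays masked as the trivalent samarium hemiketal until the quench. β-Elimination cannot occur because the leaving oxygen is 1,3 and not 1,2 to the carbanion. The two-carbon tether on the same small ring as the carbonyl holds the nucleophile over the carbonyl face, and the α-carbon presents only hydrogen on that face.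

Step 8
Reactants: 16 (2R,3R,4R)-2-(2-chloroethyl)-4-hydroxy-3-methyl-3-(4-methylpent-3-en-1-yl)cyclohexan-1-one
Product: 17 (1S,2R,3R,4R)-2-(2-chloroethyl)-1,3-dimethyl-3-(4-methylpent-3-en-1-yl)cyclohexane-1,4-diol
Conditions: MeMgBr (4 equiv), CeCl3, THF, −78 → 0 °C
Reagents that add atoms: methylmagnesium bromide C[Mg]Br
Why: In the chair with the chloroethyl and methylpentenyl groups equatorial, the axial methyl on the quaternary carbon 1,3 to the carbonyl blocks axial attack, so methyl should enter equatorially (cerium-assisted 1,2-addition) and the new tertiary hydroxyl is axial, syn to that methyl, as in the target.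

Step 9
Reactants: 17 (1S,2R,3R,4R)-2-(2-chloroethyl)-1,3-dimethyl-3-(4-methylpent-3-en-1-yl)cyclohexane-1,4-diol
Product: 19 (5aR,6R,7S,9aR)-6-(2-chloroethyl)-2,2,5a,7-tetramethyldecahydrobenzo[b]oxepine-3,7-diol (epimers at C3), via organomercurial chloride 18 (not isolated)
Conditions: Hg(OCOCF3)2, CH3NO2, −20 → 0 °C; aq. NaCl; then NaBH4, O2, DMF, 0 °C
Reagents that add atoms: dioxygen O=O
Why: Intramolecular alkoxymercuration is Markovnikov, so the equatorial secondary hydroxyl should attack the dimethyl-substituted alkene carbon (7-endo) and close ring A as the tertiary ether, and oxidative demercuration (radical capture by O2) puts a hydroxyl on the former alkene CH; that centre forms without control and is erased in step 10.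

Step 10
Reactants: 19 (5aR,6R,7S,9aR)-6-(2-chloroethyl)-2,2,5a,7-tetramethyldecahydrobenzo[b]oxepine-3,7-diol (epimers at C3)
Product: 20 (5aR,6R,7S,9aR)-6-(2-chloroethyl)-7-hydroxy-2,2,5a,7-tetramethyloctahydrobenzo[b]oxepin-3(2H)-one
Conditions: Dess–Martin periodinane, NaHCO3, CH2Cl2, rt
Reagents that add atoms: none
Why: Dess–Martin oxidation of the secondary alcohol gives the ring A ketone of the target and converges both epimers; the tertiary alcohol and the chloride are inert.

Step 11
Reactants: 20 (5aR,6R,7S,9aR)-6-(2-chloroethyl)-7-hydroxy-2,2,5a,7-tetramethyloctahydrobenzo[b]oxepin-3(2H)-one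
Product: 21 (5aR,6R,7S,9aR)-6-(2-chloroethyl)-2,2,5a,7-tetramethyl-3,7-bis(triethylsilyloxy)-2,5,5a,6,7,8,9,9a-octahydrobenzo[b]oxepine
Conditions: TESOTf (3 equiv), Et3N, CH2Cl2, −78 → 0 °C
Reagents that add atoms: triethylsilyl trifluoromethanesulfonate CC[Si](CC)(CC)OS(=O)(=O)C(F)(F)F
Why: Silyl triflate with amine base silylates the tertiary hydroxyl and turns the ketone, enolisable only toward its single α-CH2, into the silyl enol ether, masking both sites for the organolithium step.

Step 12
Reactants: 21 (5aR,6R,7S,9aR)-6-(2-chloroethyl)-2,2,5a,7-tetramethyl-3,7-bis(triethylsilyloxy)-2,5,5a,6,7,8,9,9a-octahydrobenzo[b]oxepine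
Product: 22 (5aR,6R,7S,9aR)-6-(2-iodoethyl)-2,2,5a,7-tetramethyl-3,7-bis(triethylsilyloxy)-2,5,5a,6,7,8,9,9a-octahydrobenzo[b]oxepine
Conditions: NaI, NaHCO3, acetone, reflux
Reagents that add atoms: sodium iodide [Na+].[I-]
Why: Finkelstein exchange (SN2 at the unhindered primary carbon) gives the iodide needed for lithium–iodine exchange; the silyl groups tolerate neutral iodide.

Step 13
Reactants: 23 (R)-linalool
Product: 24 (R)-1-methylcyclopent-2-en-1-ol
Conditions: second-generation Grubbs catalyst (0.5 mol %), neat, rt → 45 °C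
Reagents that add atoms: none
Why: Ring-closing metathesis between the vinyl group and the trisubstituted alkene closes the cyclopentene with loss of isobutene, and the carbinol stereocentre comes unchanged from the chiral pool.

Step 14
Reactants: 24 (R)-1-methylcyclopent-2-en-1-ol
Product: 25 (1R)-cis-2,3-epoxy-1-methylcyclopentan-1-ol (oxirane syn to the hydroxyl)
Conditions: VO(acac)2 (2 mol %), t-BuOOH, CH2Cl2, 0 °C → rt
Reagents that add atoms: tert-butyl hydroperoxide CC(C)(C)OO
Why: Vanadium-catalysed epoxidation of an allylic alcohol is delivered from the hydroxyl-bearing face, so the oxirane forms syn to the tertiary hydroxyl.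

Step 15
Reactants: 25 (1R)-cis-2,3-epoxy-1-methylcyclopentan-1-ol; 26 isobutyronitrile
Product: 28 2-[(1S,2S,3R)-2,3-dihydroxy-3-methylcyclopentyl]-2-methylpropanenitrile, via lithiated nitrile 27 (not isolated)
Conditions: 26 (3 equiv), LDA, THF, −78 °C; then 25, −78 °C → rt
Reagents that add atoms: none
Why: SN2 epoxide opening by the nitrile-stabilised tertiary carbanion should occur with inversion at the oxirane carbon remote from the quaternary carbinol, so the cyanoisopropyl group ends trans to the two hydroxyls, which stay cis to each other.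

Step 16
Reactants: 28 2-[(1S,2S,3R)-2,3-dihydroxy-3-methylcyclopentyl]-2-methylpropanenitrile
Product: 29 2-[(1S,3R)-3-hydroxy-3-methyl-2-oxocyclopentyl]-2-methylpropanenitrile
Conditions: SO3·pyridine, DMSO, i-Pr2NEt, CH2Cl2, 0 °C
Reagents that add atoms: none
Why: Parikh–Doering oxidation converts only the secondary alcohol into the ketone, leaving the tertiary alcohol and the α-CH centre intact.

Step 17
Reactants: 29 2-[(1S,3R)-3-hydroxy-3-methyl-2-oxocyclopentyl]-2-methylpropanenitrile
Product: 30 2-methyl-2-[(1S,3R)-3-methyl-2-oxo-3-(triethylsilyloxy)cyclopentyl]propanenitrile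
Conditions: TESOTf, 2,6-lutidine, CH2Cl2, −78 → 0 °C
Reagents that add atoms: triethylsilyl trifluoromethanesulfonate CC[Si](CC)(CC)OS(=O)(=O)C(F)(F)F
Why: Silyl triflate silylation protects the tertiary alcohol against the organometallic steps that follow.

Step 18
Reactants: 30 2-methyl-2-[(1S,3R)-3-methyl-2-oxo-3-(triethylsilyloxy)cyclopentyl]propanenitrile
Product: 31 2-methyl-2-[(1S,3R)-3-methyl-2-methylidene-3-(triethylsilyloxy)cyclopentyl]propanenitrile
Conditions: Zn, CH2Br2, TiCl4, THF/CH2Cl2, 0 °C → rt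
Reagents that add atoms: dibromomethane BrCBr
Why: Lombardo methylenation converts the hindered, enolisable ketone into the exocyclic alkene without base, so the neighbouring CH centre is not epimerised.

Step 19
Reactants: 31 2-methyl-2-[(1S,3R)-3-methyl-2-methylidene-3-(triethylsilyloxy)cyclopentyl]propanenitrile
Product: 33 2-methyl-2-[(1R,2R,3R)-3-methyl-2-(prop-2-en-1-yl)-3-(triethylsilyloxy)cyclopentyl]propanenitrile, via alkyl-9-BBN 32 (not isolated)
Conditions: 9-BBN, THF, 60 °C; then vinyl bromide, Pd(dppf)Cl2 (5 mol %), AsPh3, aq. K3PO4, DMF, rt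
Reagents that add atoms: vinyl bromide C=CBr
Why: 9-BBN should add to the exocyclic alkene from the face opposite to the bulky cyanoisopropyl group on the next carbon, so the boryl-methyl arm ends cis to that group, and B-alkyl Suzuki–Miyaura coupling with vinyl bromide converts it into the allyl chain.

Step 20
Reactants: 33 2-methyl-2-[(1R,2R,3R)-3-methyl-2-(prop-2-en-1-yl)-3-(triethylsilyloxy)cyclopentyl]propanenitrile
Product: 35 2,4-dimethyl-2-[(1R,2R,3R)-3-methyl-2-(prop-2-en-1-yl)-3-(triethylsilyloxy)cyclopentyl]pent-4-en-3-one, via ketimine 34 (not isolated)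
Conditions: isopropenylmagnesium bromide, CuBr (5 mol %), THF, reflux; then 1 M aq. HCl, 0 °C
Reagents that add atoms: isopropenylmagnesium bromide CC(=C)[Mg]Br; water O
Why: Grignard addition to the nitrile stops at the N-magnesio ketimine, whose hydrolysis gives the isopropenyl ketone without over-addition.

Step 21
Reactants: 35 2,4-dimethyl-2-[(1R,2R,3R)-3-methyl-2-(prop-2-en-1-yl)-3-(triethylsilyloxy)cyclopentyl]pent-4-en-3-one
Product: 36 (1R,3aR,8aR)-1,4,4,6-tetramethyl-1-(triethylsilyloxy)-2,3,3a,4,8,8a-hexahydroazulen-5(1H)-one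
Conditions: second-generation Hoveyda–Grubbs catalyst (5 mol %), toluene (5 mM), 80 °C
Reagents that add atoms: none
Why: Ring-closing metathesis of the terminal alkene with the 1,1-disubstituted enone alkene closes ring C as a 2-methylcyclohept-2-enone, helped by the gem-dimethyl group and the cis arrangement of the two arms that fixes the cis ring fusion.

Step 22
Reactants: 22 (5aR,6R,7S,9aR)-6-(2-iodoethyl)-2,2,5a,7-tetramethyl-3,7-bis(triethylsilyloxy)-2,5,5a,6,7,8,9,9a-octahydrobenzo[b]oxepine; 36 (1R,3aR,8aR)-1,4,4,6-tetramethyl-1-(triethylsilyloxy)-2,3,3a,4,8,8a-hexahydroazulen-5(1H)-one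
Product: 39 tertiary allylic methyl carbonate of the ring A/B–ring C/D 1,2-adduct, via alkyllithium 37 (not isolated), via lithium alkoxide 38 (not isolated)
Conditions: 22, t-BuLi (2.1 equiv), Et2O, −78 °C; then 36, THF, −78 °C; then ClCO2Me, −78 → 0 °C
Reagents that add atoms: methyl chloroformate COC(=O)Cl
Why: Lithium–iodine exchange gives a primary alkyllithium that should add 1,2 to the non-enolisable enone carbonyl from the convex face (syn to the ring-fusion hydrogens, away from the folded cyclopentane), and the tertiary alkoxide is trapped as the carbonate.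

Step 23
Reactants: 39 tertiary allylic methyl carbonate of the ring A/B–ring C/D 1,2-adduct
Product: 40 tris(triethylsilyl)-protected ring C olefin
Conditions: Pd(OAc)2 (10 mol %), PBu3 (10 mol %), HCO2NH4, 1,4-dioxane, 90 °C
Reagents that add atoms: none
Why: Zerovalent palladium ionises the allylic carbonate with inversion, formate gives a palladium hydride, and hydride passes from the metal to the more substituted allyl terminus (formate hydrogenolysis of the Tsuji–Trost type), so hydrogen should enter syn to the ring-fusion hydrogens, the side chain moves to the opposite face and the trisubstituted olefin results.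

Step 24
Reactants: 40 tris(triethylsilyl)-protected ring C olefin
Product: 41 ring C olefin diol ketone (the target without the oxirane oxygen)
Conditions: HF·pyridine, pyridine, THF, 0 °C → rt
Reagents that add atoms: none
Why: Fluoride cleaves both tertiary silyl ethers and the silyl enol ether, the latter returning the ring A ketone by protonation at carbon.

Step 25
Reactants: 41 ring C olefin diol ketone
Product: 43 CNP0259752.1 (target), via bromohydrin 42 (not isolated)
Conditions: NBS, THF/H2O (3:1), 0 °C; then K2CO3, MeOH, rt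
Reagents that add atoms: water O
Why: NBS should form the bromonium ion on the more open face of the ring C olefin (syn to the ring-fusion hydrogens, anti to the side chain and the folded cyclopentane), water opens it anti and base closes the bromohydrin with inversion, so the oxirane oxygen ends on the opposite face, syn to the side chain, as in the target.

**Compound list**

1 | 3-(tert-butyldimethylsilyloxy)propanal | O=CCCO[Si](C)(C)C(C)(C)C | starting material
2 | methyl propiolate | COC(=O)C#C | starting material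
3 | methyl 3-(methylzincio)prop-2-ynoate (zinc acetylide) | COC(=O)C#C[Zn]C | intermediate (not isolated)
4 | methyl (R)-6-(tert-butyldimethylsilyloxy)-4-hydroxyhex-2-ynoate | COC(=O)C#C[C@H](O)CCO[Si](C)(C)C(C)(C)C | intermediate
5 | 5-bromo-2-methylpent-2-ene | CC(C)=CCCBr | starting material
6 | (4-methylpent-3-en-1-yl)magnesium bromide | CC(C)=CCC[Mg]Br | intermediate (not isolated)
7 | methyl (Z)-3-[(R)-3-(tert-butyldimethylsilyloxy)-1-hydroxypropyl]-7-methylocta-2,6-dienoate | COC(=O)/C=C(/CCC=C(C)C)[C@H](O)CCO[Si](C)(C)C(C)(C)C | intermediate (not isolated)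
8 | (R)-5-[2-(tert-butyldimethylsilyloxy)ethyl]-4-(4-methylpent-3-en-1-yl)furan-2(5H)-one | O=C1C=C(CCC=C(C)C)[C@@H](CCO[Si](C)(C)C(C)(C)C)O1 | intermediate
9 | trimethylsilyl ketene acetal of lactone 10 | C[Si](C)(C)OC1=C[C@@](C)(CCC=C(C)C)[C@@H](CCO[Si](C)(C)C(C)(C)C)O1 | intermediate (not isolated)
10 | (4R,5R)-5-[2-(tert-butyldimethylsilyloxy)ethyl]-4-methyl-4-(4-methylpent-3-en-1-yl)dihydrofuran-2(3H)-one | O=C1C[C@@](C)(CCC=C(C)C)[C@@H](CCO[Si](C)(C)C(C)(C)C)O1 | intermediate
11 | lithium enolate of lactone 10 | [Li]OC1=C[C@@](C)(CCC=C(C)C)[C@@H](CCO[Si](C)(C)C(C)(C)C)O1 | intermediate (not isolated)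
12 | (3R,4R,5R)-5-[2-(tert-butyldimethylsilyloxy)ethyl]-3-(2-chloroethyl)-4-methyl-4-(4-methylpent-3-en-1-yl)dihydrofuran-2(3H)-one | O=C1[C@H](CCCl)[C@@](C)(CCC=C(C)C)[C@@H](CCO[Si](C)(C)C(C)(C)C)O1 | intermediate
13 | (3R,4R,5R)-3-(2-chloroethyl)-5-(2-hydroxyethyl)-4-methyl-4-(4-methylpent-3-en-1-yl)dihydrofuran-2(3H)-one | O=C1[C@H](CCCl)[C@@](C)(CCC=C(C)C)[C@@H](CCO)O1 | intermediate
14 | (3R,4R,5R)-3-(2-chloroethyl)-5-(2-iodoethyl)-4-methyl-4-(4-methylpent-3-en-1-yl)dihydrofuran-2(3H)-one | O=C1[C@H](CCCl)[C@@](C)(CCC=C(C)C)[C@@H](CCI)O1 | intermediate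
15 | diiodosamarium alkoxide of the bridged hemiketal (7-oxabicyclo[2.2.1]heptan-1-ol with chloroethyl, methyl and methylpentenyl groups) | I[Sm](I)O[C@@]12CC[C@@H](O1)[C@](C)(CCC=C(C)C)[C@H]2CCCl | intermediate (not isolated)
16 | (2R,3R,4R)-2-(2-chloroethyl)-4-hydroxy-3-methyl-3-(4-methylpent-3-en-1-yl)cyclohexan-1-one | O=C1CC[C@@H](O)[C@](C)(CCC=C(C)C)[C@H]1CCCl | intermediate
17 | (1S,2R,3R,4R)-2-(2-chloroethyl)-1,3-dimethyl-3-(4-methylpent-3-en-1-yl)cyclohexane-1,4-diol | C[C@]1(O)CC[C@@H](O)[C@](C)(CCC=C(C)C)[C@H]1CCCl | intermediate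
18 | ring A organomercurial chloride (3-chloromercurio analogue of 19) | CC1(C)O[C@@H]2CC[C@](C)(O)[C@H](CCCl)[C@@]2(C)CCC1[Hg]Cl | intermediate (not isolated)
19 | (5aR,6R,7S,9aR)-6-(2-chloroethyl)-2,2,5a,7-tetramethyldecahydrobenzo[b]oxepine-3,7-diol (epimers at C3) | CC1(C)O[C@@H]2CC[C@](C)(O)[C@H](CCCl)[C@@]2(C)CCC1O | intermediate
20 | (5aR,6R,7S,9aR)-6-(2-chloroethyl)-7-hydroxy-2,2,5a,7-tetramethyloctahydrobenzo[b]oxepin-3(2H)-one | CC1(C)O[C@@H]2CC[C@](C)(O)[C@H](CCCl)[C@@]2(C)CCC1=O | intermediate
21 | (5aR,6R,7S,9aR)-6-(2-chloroethyl)-2,2,5a,7-tetramethyl-3,7-bis(triethylsilyloxy)-2,5,5a,6,7,8,9,9a-octahydrobenzo[b]oxepine | CC1(C)O[C@@H]2CC[C@](C)(O[Si](CC)(CC)CC)[C@H](CCCl)[C@@]2(C)CC=C1O[Si](CC)(CC)CC | intermediate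
22 | (5aR,6R,7S,9aR)-6-(2-iodoethyl)-2,2,5a,7-tetramethyl-3,7-bis(triethylsilyloxy)-2,5,5a,6,7,8,9,9a-octahydrobenzo[b]oxepine | CC1(C)O[C@@H]2CC[C@](C)(O[Si](CC)(CC)CC)[C@H](CCI)[C@@]2(C)CC=C1O[Si](CC)(CC)CC | intermediate
23 | (R)-linalool [(R)-3,7-dimethylocta-1,6-dien-3-ol] | C=C[C@](C)(O)CCC=C(C)C | starting material
24 | (R)-1-methylcyclopent-2-en-1-ol | C[C@]1(O)C=CCC1 | intermediate
25 | (1R)-cis-2,3-epoxy-1-methylcyclopentan-1-ol (oxirane syn to the hydroxyl) | C[C@]1(O)[C@H]2O[C@H]2CC1 | intermediate
26 | isobutyronitrile | CC(C)C#N | starting material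
27 | 2-lithio-2-methylpropanenitrile | [Li]C(C)(C)C#N | intermediate (not isolated)
28 | 2-[(1S,2S,3R)-2,3-dihydroxy-3-methylcyclopentyl]-2-methylpropanenitrile | C[C@]1(O)[C@@H](O)[C@H](C(C)(C)C#N)CC1 | intermediate
29 | 2-[(1S,3R)-3-hydroxy-3-methyl-2-oxocyclopentyl]-2-methylpropanenitrile | C[C@]1(O)C(=O)[C@H](C(C)(C)C#N)CC1 | intermediate
30 | 2-methyl-2-[(1S,3R)-3-methyl-2-oxo-3-(triethylsilyloxy)cyclopentyl]propanenitrile | C[C@]1(O[Si](CC)(CC)CC)C(=O)[C@H](C(C)(C)C#N)CC1 | intermediate
31 | 2-methyl-2-[(1S,3R)-3-methyl-2-methylidene-3-(triethylsilyloxy)cyclopentyl]propanenitrile | C[C@]1(O[Si](CC)(CC)CC)C(=C)[C@H](C(C)(C)C#N)CC1 | intermediate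
32 | B-alkyl-9-borabicyclo[3.3.1]nonane from 31 (boryl-methyl arm cis to the cyanoisopropyl group) | C[C@]1(O[Si](CC)(CC)CC)[C@H](CB2C3CCCC2CCC3)[C@H](C(C)(C)C#N)CC1 | intermediate (not isolated)
33 | 2-methyl-2-[(1R,2R,3R)-3-methyl-2-(prop-2-en-1-yl)-3-(triethylsilyloxy)cyclopentyl]propanenitrile | C[C@]1(O[Si](CC)(CC)CC)[C@H](CC=C)[C@H](C(C)(C)C#N)CC1 | intermediate
34 | 2,4-dimethyl-2-[(1R,2R,3R)-3-methyl-2-(prop-2-en-1-yl)-3-(triethylsilyloxy)cyclopentyl]pent-4-en-3-imine | C[C@]1(O[Si](CC)(CC)CC)[C@H](CC=C)[C@H](C(C)(C)C(=N)C(C)=C)CC1 | intermediate (not isolated)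
35 | 2,4-dimethyl-2-[(1R,2R,3R)-3-methyl-2-(prop-2-en-1-yl)-3-(triethylsilyloxy)cyclopentyl]pent-4-en-3-one | C[C@]1(O[Si](CC)(CC)CC)[C@H](CC=C)[C@H](C(C)(C)C(=O)C(C)=C)CC1 | intermediate
36 | (1R,3aR,8aR)-1,4,4,6-tetramethyl-1-(triethylsilyloxy)-2,3,3a,4,8,8a-hexahydroazulen-5(1H)-one | CC1=CC[C@@H]2[C@@H](CC[C@@]2(C)O[Si](CC)(CC)CC)C(C)(C)C1=O | intermediate
37 | primary alkyllithium from 22 (lithium in place of iodine) | CC1(C)O[C@@H]2CC[C@](C)(O[Si](CC)(CC)CC)[C@H](CC[Li])[C@@]2(C)CC=C1O[Si](CC)(CC)CC | intermediate (not isolated)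
38 | lithium alkoxide of the tertiary allylic 1,2-adduct (side chain syn to the ring-fusion hydrogens) | CC1(C)O[C@@H]2CC[C@](C)(O[Si](CC)(CC)CC)[C@H](CC[C@]3(O[Li])C(C)=CC[C@@H]4[C@@H](CC[C@@]4(C)O[Si](CC)(CC)CC)C3(C)C)[C@@]2(C)CC=C1O[Si](CC)(CC)CC | intermediate (not isolated)
39 | tertiary allylic methyl carbonate of the ring A/B–ring C/D 1,2-adduct | CC1(C)O[C@@H]2CC[C@](C)(O[Si](CC)(CC)CC)[C@H](CC[C@]3(OC(=O)OC)C(C)=CC[C@@H]4[C@@H](CC[C@@]4(C)O[Si](CC)(CC)CC)C3(C)C)[C@@]2(C)CC=C1O[Si](CC)(CC)CC | intermediate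
40 | tris(triethylsilyl)-protected ring C olefin (two tertiary silyl ethers, ring A silyl enol ether) | CC1(C)O[C@@H]2CC[C@](C)(O[Si](CC)(CC)CC)[C@H](CC[C@@H]3C(C)(C)[C@@H]4CC[C@@](C)(O[Si](CC)(CC)CC)[C@@H]4CC=C3C)[C@@]2(C)CC=C1O[Si](CC)(CC)CC | intermediate
41 | ring C olefin diol ketone (the target without the oxirane oxygen) | CC1(C)O[C@@H]2CC[C@](C)(O)[C@H](CC[C@@H]3C(C)(C)[C@@H]4CC[C@@](C)(O)[C@@H]4CC=C3C)[C@@]2(C)CCC1=O | intermediate
42 | ring C bromohydrin (bromine syn to the ring-fusion hydrogens, tertiary hydroxyl anti) | CC1(C)O[C@@H]2CC[C@](C)(O)[C@H](CC[C@@H]3C(C)(C)[C@@H]4CC[C@@](C)(O)[C@@H]4C[C@@H](Br)[C@]3(C)O)[C@@]2(C)CCC1=O | intermediate (not isolated)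
43 | CNP0259752.1 | CC1(C)O[C@@H]2CC[C@](C)(O)[C@H](CC[C@@H]3C(C)(C)[C@@H]4CC[C@@](C)(O)[C@@H]4C[C@@H]4O[C@@]43C)[C@@]2(C)CCC1=O | target

**Totals and risks**

Total step count: 25. Longest linear sequence: 16 steps (steps 1–12, then 22–25).

Steps most likely to fail:

Step 9. The seven-membered closure may be too slow, so that the mercurinium ion is captured by an external nucleophile, or the organomercurial may revert to the alkene during demercuration. The fallback sets out from 17 and comes back at 19. Epoxidation of the trisubstituted alkene with 3-chloroperbenzoic acid (NaHCO3, CH2Cl2, 0 °C) gives epoxy diol F1. Lewis-acid promoted opening (BF3·OEt2, CH2Cl2, −78 °C) by the secondary hydroxyl at the tertiary oxirane carbon then closes ring A with the hydroxyl already on the neighbouring carbon.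

Step 23. Hydride may be delivered to the less hindered allyl terminus, or β-hydride elimination may give dienes, so that the olefin position and the side-chain CH configuration are lost. The fallback sets out from 22 and 36 and comes back at 40. The union of step 22 is repeated with an aqueous quench to give tertiary allylic alcohol F2. Catalytic Ph3SiOReO3 (Et2O, 0 °C) shifts the hydroxyl suprafacially to the secondary allylic position, giving alcohol F3 with a tetrasubstituted olefin. Mitsunobu displacement with 2-nitrobenzenesulfonylhydrazide (PPh3, diethyl azodicarboxylate, THF, −30 °C) gives sulfonylhydrazine F4 with inversion. On warming it loses the sulfinic acid to give allylic diazene F5, whose sigmatropic loss of dinitrogen delivers hydrogen to the side-chain carbon on the face of the nitrogen and returns the trisubstituted olefin 40.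

Step 7. The alkylsamarium may be protonated (simple loss of iodine) before it reaches the lactone carbonyl through the bridged transition state. The fallback sets out from 14 and comes back at 16. Sodium benzenesulfinate (DMF, rt) displaces the iodide to give sulfone F6. LiN(SiMe3)2 (2.2 equiv, THF, −78 → 0 °C) deprotonates the unhindered sulfonyl CH2 in preference to the hindered tertiary lactone α-CH, and the carbanion is acylated by the lactone to give β-keto sulfone F7 with the hydroxyl set free. Aluminium amalgam (THF/H2O, rt) removes the sulfonyl group to give 16.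

Further compounds
F1 | step 9 | (1S,2R,3R,4R)-2-(2-chloroethyl)-3-[2-(3,3-dimethyloxiran-2-yl)ethyl]-1,3-dimethylcyclohexane-1,4-diol (oxirane epimers) | C[C@]1(O)CC[C@@H](O)[C@](C)(CCC2OC2(C)C)[C@H]1CCCl
F2 | step 23 | tertiary allylic alcohol of the ring A/B–ring C/D 1,2-adduct | CC1(C)O[C@@H]2CC[C@](C)(O[Si](CC)(CC)CC)[C@H](CC[C@]3(O)C(C)=CC[C@@H]4[C@@H](CC[C@@]4(C)O[Si](CC)(CC)CC)C3(C)C)[C@@]2(C)CC=C1O[Si](CC)(CC)CC
F3 | step 23 | transposed secondary allylic alcohol (tetrasubstituted ring C olefin, hydroxyl anti to the ring-fusion hydrogens) | CC1(C)O[C@@H]2CC[C@](C)(O[Si](CC)(CC)CC)[C@H](CCC3=C(C)[C@@H](O)C[C@@H]4[C@@H](CC[C@@]4(C)O[Si](CC)(CC)CC)C3(C)C)[C@@]2(C)CC=C1O[Si](CC)(CC)CC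
F4 | step 23 | N-allyl-N-(2-nitrobenzenesulfonyl)hydrazine from F3 (nitrogen syn to the ring-fusion hydrogens) | CC1(C)O[C@@H]2CC[C@](C)(O[Si](CC)(CC)CC)[C@H](CCC3=C(C)[C@H](N(N)S(=O)(=O)c5ccccc5[N+](=O)[O-])C[C@@H]4[C@@H](CC[C@@]4(C)O[Si](CC)(CC)CC)C3(C)C)[C@@]2(C)CC=C1O[Si](CC)(CC)CC
F5 | step 23 | allylic diazene from F4 | CC1(C)O[C@@H]2CC[C@](C)(O[Si](CC)(CC)CC)[C@H](CCC3=C(C)[C@H](N=N)C[C@@H]4[C@@H](CC[C@@]4(C)O[Si](CC)(CC)CC)C3(C)C)[C@@]2(C)CC=C1O[Si](CC)(CC)CC
F6 | step 7 | (3R,4R,5R)-3-(2-chloroethyl)-4-methyl-4-(4-methylpent-3-en-1-yl)-5-[2-(phenylsulfonyl)ethyl]dihydrofuran-2(3H)-one | O=C1[C@H](CCCl)[C@@](C)(CCC=C(C)C)[C@@H](CCS(=O)(=O)c2ccccc2)O1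
F7 | step 7 | (2R,3R,4R)-2-(2-chloroethyl)-4-hydroxy-3-methyl-3-(4-methylpent-3-en-1-yl)-6-(phenylsulfonyl)cyclohexan-1-one (epimers at the sulfonyl carbon) | O=C1C(S(=O)(=O)c2ccccc2)C[C@@H](O)[C@](C)(CCC=C(C)C)[C@H]1CCCl
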